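Ring C of the flavonol is dissected at C3, the single oxygen-bearing carbon lying between the C4 carbonyl and the O1-bound C2. Both neighbours are acyl carbons that can be hung on ring A beforehand: C4 as an aroyl chloride on C4a, C2 as the 4-prenyloxybenzoate on the C8a oxygen. An alkoxymethylene phosphorus ylide then supplies C3 with its oxygen: acylation forges C3–C4, and the resulting acylphosphorane olefinates the adjacent ester to form C2=C3 and close the pyranone in the same flask. The precursor is a fully substituted O-aroylsalicyloyl chloride made from methyl 4-O-methylgallate; two deprotections finish the synthesis.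

Key step: step 10

Remark: the target has no stereocentre and no stereogenic double bond, so it is achiral and no enantiomer has to be controlled; prenyl = 3-methylbut-2-en-1-yl throughout.

Step 1
Reactants: 1 methyl 3,5-dihydroxy-4-methoxybenzoate
Product: 2 methyl 4-methoxy-3,5-bis(methoxymethoxy)benzoate
Conditions: MOMCl, i-Pr2NEt, CH2Cl2, 0 °C → rt
Reagents that add atoms: chloromethyl methyl ether, COCCl
Why: Williamson-type O-alkylation of both phenols by the reactive α-chloro ether under a hindered amine base should be clean, and the two hydroxyls are equivalent by symmetry so no selectivity is needed.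

Step 2
Reactants: 2 methyl 4-methoxy-3,5-bis(methoxymethoxy)benzoate
Product: 3 [4-methoxy-3,5-bis(methoxymethoxy)phenyl]methanol
Conditions: LiAlH4, THF, 0 °C; aqueous NaOH work-up
Reagents that add atoms: none
Why: Hydride reduction of an aryl ester (LiAlH4 reduction) should give the benzylic alcohol, the MOM acetals and aryl ethers being inert to hydride.

Step 3
Reactants: 3 [4-methoxy-3,5-bis(methoxymethoxy)phenyl]methanol
Product: 4 4-methoxy-3,5-bis(methoxymethoxy)benzaldehyde
Conditions: activated MnO2, CH2Cl2, rt
Reagents that add atoms: none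
Why: Heterogeneous MnO2 oxidation is selective for benzylic alcohols, stops at the aldehyde and leaves acetals untouched.

Step 4
Reactants: 4 4-methoxy-3,5-bis(methoxymethoxy)benzaldehyde
Product: 6 4-methoxy-3,5-bis(methoxymethoxy)phenol, via aryl formate 5 (not isolated)
Conditions: mCPBA, CH2Cl2, 0 °C → rt; then K2CO3 (cat.), MeOH, 0 °C
Reagents that add atoms: meta-chloroperoxybenzoic acid, O=C(OO)c1cccc(Cl)c1
Why: Baeyer–Villiger (Dakin-type) oxidation should proceed with migration of the electron-rich aryl group to give the formate, as is usual for 3,4,5-trialkoxybenzaldehydes, and methanolysis of this very labile ester then frees the phenol.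

Step 5
Reactants: 6 4-methoxy-3,5-bis(methoxymethoxy)phenol
Product: 7 2-hydroxy-5-methoxy-4,6-bis(methoxymethoxy)benzaldehyde
Conditions: MgCl2, Et3N, (CH2O)n, MeCN, 80 °C
Reagents that add atoms: paraformaldehyde (formaldehyde), C=O
Why: Magnesium-mediated ortho-formylation (Casnati–Skattebøl) delivers formaldehyde to the ortho carbon within the magnesium phenoxide chelate while a second formaldehyde takes up hydride; the two ortho positions are equivalent, the para position is blocked by OMe, and the weakly basic medium should spare the MOM acetals.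

Step 6
Reactants: 8 4-hydroxybenzoic acid; 9 prenyl bromide
Product: 11 4-(prenyloxy)benzoic acid, via prenyl 4-(prenyloxy)benzoate 10 (not isolated)
Conditions: K2CO3, DMF, rt; then 2 M NaOH, MeOH, 60 °C; 1 M HCl to pH 3, 0 °C
Reagents that add atoms: sodium hydroxide, [Na+].[OH-]
Why: Williamson SN2 alkylation of both phenoxide and carboxylate by the allylic bromide, followed by saponification of the prenyl ester, should leave only the base-stable aryl prenyl ether.

Step 7
Reactants: 7 2-hydroxy-5-methoxy-4,6-bis(methoxymethoxy)benzaldehyde; 11 4-(prenyloxy)benzoic acid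
Product: 12 2-formyl-4-methoxy-3,5-bis(methoxymethoxy)phenyl 4-(prenyloxy)benzoate
Conditions: EDC·HCl, DMAP, CH2Cl2, 0 °C → rt
Reagents that add atoms: none
Why: Steglich esterification via the DMAP-derived acylpyridinium should acylate the only free hydroxyl, and it avoids an aroyl chloride and HCl that could harm the prenyl ether or the MOM acetals.

Step 8
Reactants: 12 2-formyl-4-methoxy-3,5-bis(methoxymethoxy)phenyl 4-(prenyloxy)benzoate
Product: 13 3-methoxy-2,4-bis(methoxymethoxy)-6-(4-prenyloxybenzoyloxy)benzoic acid
Conditions: NaClO2, NaH2PO4, 2-methyl-2-butene (large excess), t-BuOH/THF/H2O, 0 °C → rt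
Reagents that add atoms: sodium chlorite, [Na+].[O-]Cl=O
Why: Pinnick oxidation at about pH 4 should convert the hindered aldehyde into the acid without touching the aryl ester or the acetals, the excess scavenger alkene intercepting hypochlorous acid before it reaches the prenyl alkene or the electron-rich ring.

Step 9
Reactants: 13 3-methoxy-2,4-bis(methoxymethoxy)-6-(4-prenyloxybenzoyloxy)benzoic acid
Product: 14 3-methoxy-2,4-bis(methoxymethoxy)-6-(4-prenyloxybenzoyloxy)benzoyl chloride (crude, used at once)
Conditions: 1-chloro-N,N,2-trimethylprop-1-en-1-amine, CH2Cl2, 0 °C → rt; evaporate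
Reagents that add atoms: 1-chloro-N,N,2-trimethylprop-1-en-1-amine (Ghosez reagent), CC(C)=C(Cl)N(C)C
Why: Neutral acid chloride formation through an acyloxy-iminium chloride releases an amide and no free HCl, so the MOM acetals, the aryl ester and the prenyl ether should survive.

Step 10
Reactants: 14 3-methoxy-2,4-bis(methoxymethoxy)-6-(4-prenyloxybenzoyloxy)benzoyl chloride; 15 [2-(trimethylsilyl)ethoxymethyl]triphenylphosphonium chloride
Product: 19 6-methoxy-5,7-bis(methoxymethoxy)-4'-prenyloxy-3-[2-(trimethylsilyl)ethoxy]flavone, via alkoxymethylene ylide 16 (not isolated), via acylphosphonium chloride 17 (not isolated), via alpha-alkoxy acylphosphorane 18 (not isolated)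
Conditions: 15 (2.3 equiv), NaHMDS (2.2 equiv), THF, −78 → 0 °C; add 14 in THF, −78 °C → rt; then PhMe, 100 °C
Reagents that add atoms: none
Why: Proposed new method: the non-stabilised ylide 16 should be C-acylated by the acid chloride at low temperature to give salt 17 (new C3–C4 bond), which a second equivalent of 16 deprotonates by transylidation to the alpha-alkoxy acylphosphorane 18. On warming, the ylide carbon of 18 adds to the neighbouring aryl ester carbonyl in a 6-exo-trig closure and the oxaphosphetane collapses with loss of triphenylphosphine oxide, giving C2=C3 and the pyranone ring C, whose ring oxygen O1 is the ester oxygen already in place. The closest known reaction type is the intramolecular ester Wittig of (2-acyloxyphenacylidene)phosphoranes that delivers chromones and flavones; the untested element is the alkoxy substituent on the ylide carbon, which should make the ylide less stabilised and more nucleophilic, though more hindered. No stereocentre is formed. The step needs acylation at the acid chloride and not at the aryl ester, which the large electrophilicity gap at −78 °C and slow addition of 14 to the ylide should secure; the 4-prenyloxybenzoate is the only ester within reach of the ylide carbon, so ring closure has a single regiochemical outcome.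

Step 11
Reactants: 19 6-methoxy-5,7-bis(methoxymethoxy)-4'-prenyloxy-3-[2-(trimethylsilyl)ethoxy]flavone
Product: 20 3-hydroxy-6-methoxy-5,7-bis(methoxymethoxy)-4'-prenyloxyflavone
Conditions: TBAF (4 equiv), THF, rt → 50 °C, argon; aqueous NH4Cl
Reagents that add atoms: none
Why: Fluoride attack at silicon triggers β-elimination of the 2-silylethyl ether to ethene, fluorotrimethylsilane and the flavonol enolate, a good leaving group because the enol is acidic; MOM acetals, the aryl prenyl ether and the pyranone should tolerate fluoride.

Step 12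
Reactants: 20 3-hydroxy-6-methoxy-5,7-bis(methoxymethoxy)-4'-prenyloxyflavone
Product: 21 3,5,7-trihydroxy-6-methoxy-4'-prenyloxyflavone
Conditions: 3 M aqueous HCl (about 10 equiv), MeOH/THF 3:1, rt (not above 40 °C)
Reagents that add atoms: none
Why: Acid-catalysed acetal solvolysis (MOM ether cleavage) should free both phenols, since the phenolic formaldehyde acetals ionise far more readily in dilute acid at room temperature than the aryl prenyl ether or its trisubstituted alkene.

Compound list
1 | methyl 3,5-dihydroxy-4-methoxybenzoate | COC(=O)c1cc(O)c(OC)c(O)c1 | starting material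
2 | methyl 4-methoxy-3,5-bis(methoxymethoxy)benzoate | COCOc1cc(C(=O)OC)cc(OCOC)c1OC | intermediate
3 | [4-methoxy-3,5-bis(methoxymethoxy)phenyl]methanol | COCOc1cc(CO)cc(OCOC)c1OC | intermediate
4 | 4-methoxy-3,5-bis(methoxymethoxy)benzaldehyde | COCOc1cc(C=O)cc(OCOC)c1OC | intermediate
5 | 4-methoxy-3,5-bis(methoxymethoxy)phenyl formate | COCOc1cc(OC=O)cc(OCOC)c1OC | intermediate (not isolated)
6 | 4-methoxy-3,5-bis(methoxymethoxy)phenol | COCOc1cc(O)cc(OCOC)c1OC | intermediate
7 | 2-hydroxy-5-methoxy-4,6-bis(methoxymethoxy)benzaldehyde | COCOc1cc(O)c(C=O)c(OCOC)c1OC | intermediate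
8 | 4-hydroxybenzoic acid | O=C(O)c1ccc(O)cc1 | starting material
9 | prenyl bromide (1-bromo-3-methylbut-2-ene) | CC(C)=CCBr | starting material
10 | 3-methylbut-2-en-1-yl 4-[(3-methylbut-2-en-1-yl)oxy]benzoate | CC(C)=CCOC(=O)c1ccc(OCC=C(C)C)cc1 | intermediate (not isolated)
11 | 4-[(3-methylbut-2-en-1-yl)oxy]benzoic acid | CC(C)=CCOc1ccc(C(=O)O)cc1 | intermediate
12 | 2-formyl-4-methoxy-3,5-bis(methoxymethoxy)phenyl 4-[(3-methylbut-2-en-1-yl)oxy]benzoate | COCOc1cc(OC(=O)c2ccc(OCC=C(C)C)cc2)c(C=O)c(OCOC)c1OC | intermediate
13 | 3-methoxy-2,4-bis(methoxymethoxy)-6-(4-prenyloxybenzoyloxy)benzoic acid | COc1c(OCOC)cc(OC(=O)c2ccc(OCC=C(C)C)cc2)c(C(=O)O)c1OCOC | intermediate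
14 | 3-methoxy-2,4-bis(methoxymethoxy)-6-(4-prenyloxybenzoyloxy)benzoyl chloride | COc1c(OCOC)cc(OC(=O)c2ccc(OCC=C(C)C)cc2)c(C(Cl)=O)c1OCOC | intermediate
15 | [2-(trimethylsilyl)ethoxymethyl]triphenylphosphonium chloride | C[Si](C)(C)CCOC[P+](c1ccccc1)(c1ccccc1)c1ccccc1.[Cl-] | starting material
16 | [2-(trimethylsilyl)ethoxymethylene]triphenylphosphorane | C[Si](C)(C)CCOC=P(c1ccccc1)(c1ccccc1)c1ccccc1 | intermediate (not isolated)
17 | {2-[3-methoxy-2,4-bis(methoxymethoxy)-6-(4-prenyloxybenzoyloxy)phenyl]-2-oxo-1-[2-(trimethylsilyl)ethoxy]ethyl}triphenylphosphonium chloride (racemic at the phosphorus-bearing carbon, transient) | COc1c(OCOC)cc(OC(=O)c2ccc(OCC=C(C)C)cc2)c(C(=O)C(OCC[Si](C)(C)C)[P+](c2ccccc2)(c2ccccc2)c2ccccc2)c1OCOC.[Cl-] | intermediate (not isolated)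
18 | {2-[3-methoxy-2,4-bis(methoxymethoxy)-6-(4-prenyloxybenzoyloxy)phenyl]-2-oxo-1-[2-(trimethylsilyl)ethoxy]ethylidene}triphenylphosphorane | COc1c(OCOC)cc(OC(=O)c2ccc(OCC=C(C)C)cc2)c(C(=O)C(OCC[Si](C)(C)C)=P(c2ccccc2)(c2ccccc2)c2ccccc2)c1OCOC | intermediate (not isolated)
19 | 6-methoxy-5,7-bis(methoxymethoxy)-4'-prenyloxy-3-[2-(trimethylsilyl)ethoxy]flavone | COc1c(OCOC)cc2oc(-c3ccc(OCC=C(C)C)cc3)c(OCC[Si](C)(C)C)c(=O)c2c1OCOC | intermediate
20 | 3-hydroxy-6-methoxy-5,7-bis(methoxymethoxy)-4'-prenyloxyflavone | COc1c(OCOC)cc2oc(-c3ccc(OCC=C(C)C)cc3)c(O)c(=O)c2c1OCOC | intermediate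
21 | 3,5,7-trihydroxy-6-methoxy-4'-prenyloxyflavone | COc1c(O)cc2oc(-c3ccc(OCC=C(C)C)cc3)c(O)c(=O)c2c1O | target

Total step count: 12. Longest linear sequence: 11 steps (steps 1–5 and 7–12; step 6 is the one-step side branch).

Steps most likely to fail

1. Step 10 (Proposed new method). The non-stabilised ylide may attack the aryl ester in competition with the acid chloride, stripping the aroyl group. Alternatively the hindered, fully substituted ylide carbon may fail to add to the ester carbonyl, so that the acylphosphorane survives heating. The fallback uses known chemistry and sets out from 14. Acylation of methylenetriphenylphosphorane (2.2 equiv, from methyltriphenylphosphonium bromide and NaHMDS, THF, −78 °C) should give {2-[3-methoxy-2,4-bis(methoxymethoxy)-6-(4-prenyloxybenzoyloxy)phenyl]-2-oxoethylidene}triphenylphosphorane F1. Heating F1 in toluene should close it by the established intramolecular ester Wittig to 6-methoxy-5,7-bis(methoxymethoxy)-4'-prenyloxyflavone F2. Deprotonation at C3 with LDA (THF, −78 °C) gives the 3-lithioflavone F3, and trimethyl borate converts this into the dimethyl flavon-3-ylboronate F4. Oxidation with H2O2/AcOH then delivers 20, where the route is rejoined; step 11 is not needed on this path.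

2. Step 9. The neighbouring MOM acetal oxygen may take part in the acyl chloride, closing to a benzodioxinone with loss of chloromethane, or adventitious HCl may cleave an acetal, so that the chloride does not reach step 10 intact. The fallback sets out from 13. Silylation with N,O-bis(trimethylsilyl)acetamide (CH2Cl2, rt) gives trimethylsilyl 3-methoxy-2,4-bis(methoxymethoxy)-6-(4-prenyloxybenzoyloxy)benzoate F5, a neutral acyl donor that carries no halide. Silyl esters are known to acylate non-stabilised ylides, with the expelled silanolate acting as the base. Treatment of F5 with ylide 16 should therefore lead to acylphosphorane 18, where the route is rejoined inside step 10.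

3. Step 12. Acid may ionise the aryl prenyl ether (loss of the prenyl group) or add methanol or HCl across the alkene before the less reactive 7-O-MOM acetal has gone. The fallback sets out from 20 and replaces protic solvolysis by aprotic silyl transfer. TMSOTf/2,2'-bipyridyl (CH2Cl2, 0 °C → rt) exchanges each aryl MOM acetal for a trimethylsilyl ether under buffered conditions and silylates the 3-OH, giving 6-methoxy-4'-prenyloxy-3,5,7-tris(trimethylsilyloxy)flavone F6. Brief aqueous methanol work-up hydrolyses the silyl ethers and returns the route at 21.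

Step 11 is judged safer than these three because the leaving group of the fragmentation is the stabilised flavonol enolate.

Further compounds
F1 | step 10 | {2-[3-methoxy-2,4-bis(methoxymethoxy)-6-(4-prenyloxybenzoyloxy)phenyl]-2-oxoethylidene}triphenylphosphorane | COc1c(OCOC)cc(OC(=O)c2ccc(OCC=C(C)C)cc2)c(C(=O)C=P(c2ccccc2)(c2ccccc2)c2ccccc2)c1OCOC
F2 | step 10 | 6-methoxy-5,7-bis(methoxymethoxy)-4'-prenyloxyflavone | COc1c(OCOC)cc2oc(-c3ccc(OCC=C(C)C)cc3)cc(=O)c2c1OCOC
F3 | step 10 | 3-lithio-6-methoxy-5,7-bis(methoxymethoxy)-4'-prenyloxyflavone | COc1c(OCOC)cc2oc(-c3ccc(OCC=C(C)C)cc3)c([Li])c(=O)c2c1OCOC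
F4 | step 10 | dimethyl [6-methoxy-5,7-bis(methoxymethoxy)-4'-prenyloxyflavon-3-yl]boronate | COc1c(OCOC)cc2oc(-c3ccc(OCC=C(C)C)cc3)c(B(OC)OC)c(=O)c2c1OCOC
F5 | step 9 | trimethylsilyl 3-methoxy-2,4-bis(methoxymethoxy)-6-(4-prenyloxybenzoyloxy)benzoate | COc1c(OCOC)cc(OC(=O)c2ccc(OCC=C(C)C)cc2)c(C(=O)O[Si](C)(C)C)c1OCOC
F6 | step 12 | 6-methoxy-4'-prenyloxy-3,5,7-tris(trimethylsilyloxy)flavone | COc1c(O[Si](C)(C)C)cc2oc(-c3ccc(OCC=C(C)C)cc3)c(O[Si](C)(C)C)c(=O)c2c1O[Si](C)(C)C
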